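**Plan**
1. Retrosynthesis: cut the aryl O–Ac bond (phenol mask), then take the pyrone C2=C3 double bond back to a chroman-4-one. Next cut the C2–CH2 bond between pyrone C-2 and the ethylene chain, giving a 2-arylethyl radical (a propanoic acid minus CO2) and a chromone-3-carboxylic acid. Finally take the pyrone ring back to an o-hydroxyacetophenone.
2. Enabling feature: the O1–C2=C3–C4=O vinylogous ester of the γ-pyrone ring. C-2 is its electrophilic β-carbon and accepts a nucleophilic alkyl radical; a CO2H helper on C-3 sharpens this and leaves as CO2 in the same flask.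
3. Forward order: the pyrone ring is built on the dimethoxyarene (steps 1–2) and the side-chain acid is masked and activated (steps 3–4). The two halves are joined at C-2 (step 5), the pyrone oxidation level is restored (step 6) and the phenol is unmasked (step 7).
4. Stereochemistry: the target has no stereocentre. The C-2 centre created in step 5 is racemic and is erased in step 6.

Key step: step 5

Remark: the target is achiral, so "single enantiomer" is read as the constitution shown and no asymmetric step is needed.

**Step 1**
Reactants: 1 1-(2-hydroxy-4,5-dimethoxyphenyl)ethan-1-one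
Product: 2 6,7-dimethoxy-4-oxo-4H-chromene-3-carbaldehyde
Conditions: POCl3 (3 equiv), DMF, 0 → 50 °C; then ice–H2O
Reagents that add atoms: N,N-dimethylformamide (CN(C)C=O); water (O)
Why: Vilsmeier–Haack double formylation of the acetyl CH3; the phenol oxygen closes the pyrone onto one iminium carbon (becoming C-2) and the second iminium hydrolyses to the 3-CHO, the standard route from 2-hydroxyacetophenones to 3-formylchromones.

**Step 2**
Reactants: 2 6,7-dimethoxy-4-oxo-4H-chromene-3-carbaldehyde
Product: 3 6,7-dimethoxy-4-oxo-4H-chromene-3-carboxylic acid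
Conditions: NaClO2, H2NSO3H, CH2Cl2/H2O, 0 °C → rt
Reagents that add atoms: sodium chlorite ([Na+].[O-]Cl=O)
Why: Pinnick (Lindgren) oxidation of the aldehyde to the acid; sulfamic acid traps hypochlorous acid so the electron-rich ring and the pyrone should stay untouched, as established for 3-formylchromones.

**Step 3**
Reactants: 4 3-(4-hydroxy-3-methoxyphenyl)propanoic acid (dihydroferulic acid)
Product: 5 3-(4-acetoxy-3-methoxyphenyl)propanoic acid
Conditions: Ac2O (1.5 equiv), aq. NaOH (3 equiv), 0 °C; then aq. HCl to pH 2
Reagents that add atoms: acetic anhydride (CC(=O)OC(C)=O)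
Why: Schotten–Baumann O-acetylation of the phenoxide (the carboxylate is not retained as an anhydride in water); the mask removes the phenolic O–H that would otherwise donate a hydrogen atom to the alkyl radical in step 5.

**Step 4**
Reactants: 5 3-(4-acetoxy-3-methoxyphenyl)propanoic acid
Product: 6 1,3-dioxoisoindolin-2-yl 3-(4-acetoxy-3-methoxyphenyl)propanoate
Conditions: N-hydroxyphthalimide (1.1 equiv), DIC (1.1 equiv), CH2Cl2, 0 °C → rt
Reagents that add atoms: N-hydroxyphthalimide (O=C1c2ccccc2C(=O)N1O)
Why: carbodiimide (Steglich-type) esterification to the redox-active N-(acyloxy)phthalimide; no nucleophilic catalyst is used, so the aryl acetate should not be transacylated.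

**Step 5**
Reactants: 3 6,7-dimethoxy-4-oxo-4H-chromene-3-carboxylic acid (1.0 equiv); 6 1,3-dioxoisoindolin-2-yl 3-(4-acetoxy-3-methoxyphenyl)propanoate (1.5 equiv)
Product: 8 rac-4-[2-(6,7-dimethoxy-4-oxochroman-2-yl)ethyl]-2-methoxyphenyl acetate, via 4-oxochromane-3-carboxylic acid adduct 7 (not isolated)
Conditions: Ru(bpy)3(PF6)2 (2 mol%), i-Pr2NEt (3 equiv), degassed CH2Cl2, blue LEDs (450 nm), rt; then 1 M HCl work-up
Reagents that add atoms: none
Why: Excited Ru(II) is quenched reductively by i-Pr2NEt, and the resulting Ru(I) transfers an electron to ester 6, which fragments to phthalimide anion, CO2 and the primary radical ArCH2CH2•; this adds to C-2 of the pyrone of 3, the C-3 radical (flanked by C4=O and the carboxylate) is reduced and protonated to β-keto acid 7, and 7 loses CO2 to give 8. The closest known reaction type is the visible-light doubly decarboxylative Giese reaction of chromone-3-carboxylic acids with N-(acyloxy)phthalimides, which gives 2-alkylchroman-4-ones. No ring is closed. The new stereocentre at C-2 (and the transient one at C-3 of 7) forms without control, which is acceptable because step 6 makes C-2 sp2 and the target is achiral. The step needs attack at C-2 rather than at C-3 or an arene, and this is secured by polarity matching: C-2 is the β-carbon of both C4=O and the C-3 carboxyl (an alkylidene-1,3-dicarbonyl-type acceptor next to O1), so it carries the largest LUMO coefficient and should trap the nucleophilic radical faster than hydrogen-atom transfer can reduce it, with the phenol masked as acetate so that no O–H competes.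

**Step 6**
Reactants: 8 rac-4-[2-(6,7-dimethoxy-4-oxochroman-2-yl)ethyl]-2-methoxyphenyl acetate
Product: 9 4-[2-(6,7-dimethoxy-4-oxo-4H-chromen-2-yl)ethyl]-2-methoxyphenyl acetate
Conditions: Pd(TFA)2 (10 mol%), DMSO (20 mol%), O2 (1 atm), AcOH, 80 °C
Reagents that add atoms: none
Why: Pd(II)-catalysed aerobic α,β-dehydrogenation of a ketone (Stahl-type): a Pd enolate at C-3 undergoes β-hydride elimination of the C2–H and O2 reoxidises palladium; only the C2=C3 alkene can form, it completes the conjugated γ-pyrone, and the C-2 stereocentre is erased.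

**Step 7**
Reactants: 9 4-[2-(6,7-dimethoxy-4-oxo-4H-chromen-2-yl)ethyl]-2-methoxyphenyl acetate
Product: 10 2-[2-(4-hydroxy-3-methoxyphenyl)ethyl]-6,7-dimethoxy-4H-chromen-4-one (target)
Conditions: HCl (1.25 M in MeOH), rt
Reagents that add atoms: none
Why: acid-catalysed transesterification (methanolysis) of the aryl acetate; the chromone is stable to acid (it is base- and nucleophile-sensitive) and the methyl ethers should be unaffected.

**Compound list**
1 | 1-(2-hydroxy-4,5-dimethoxyphenyl)ethan-1-one | CC(=O)c1cc(OC)c(OC)cc1O | starting material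
2 | 6,7-dimethoxy-4-oxo-4H-chromene-3-carbaldehyde | O=Cc1coc2cc(OC)c(OC)cc2c1=O | intermediate
3 | 6,7-dimethoxy-4-oxo-4H-chromene-3-carboxylic acid | O=C(O)c1coc2cc(OC)c(OC)cc2c1=O | intermediate
4 | 3-(4-hydroxy-3-methoxyphenyl)propanoic acid | COc1cc(CCC(=O)O)ccc1O | starting material
5 | 3-(4-acetoxy-3-methoxyphenyl)propanoic acid | COc1cc(CCC(=O)O)ccc1OC(C)=O | intermediate
6 | 1,3-dioxoisoindolin-2-yl 3-(4-acetoxy-3-methoxyphenyl)propanoate | COc1cc(CCC(=O)ON2C(=O)c3ccccc3C2=O)ccc1OC(C)=O | intermediate
7 | 2-[2-(4-acetoxy-3-methoxyphenyl)ethyl]-6,7-dimethoxy-4-oxochromane-3-carboxylic acid (racemic, diastereomer mixture, not isolated) | COc1cc(CCC2Oc3cc(OC)c(OC)cc3C(=O)C2C(=O)O)ccc1OC(C)=O | intermediate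
8 | rac-4-[2-(6,7-dimethoxy-4-oxochroman-2-yl)ethyl]-2-methoxyphenyl acetate | COc1cc(CCC2CC(=O)c3cc(OC)c(OC)cc3O2)ccc1OC(C)=O | intermediate
9 | 4-[2-(6,7-dimethoxy-4-oxo-4H-chromen-2-yl)ethyl]-2-methoxyphenyl acetate | COc1cc(CCc2cc(=O)c3cc(OC)c(OC)cc3o2)ccc1OC(C)=O | intermediate
10 | 2-[2-(4-hydroxy-3-methoxyphenyl)ethyl]-6,7-dimethoxy-4H-chromen-4-one | COc1cc(CCc2cc(=O)c3cc(OC)c(OC)cc3o2)ccc1O | target

**Totals**
Total step count: 7. Longest linear sequence: 5 steps (steps 1, 2, 5, 6, 7, or steps 3, 4, 5, 6, 7).

**Steps most likely to fail**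

Step 5. Hydrogen-atom transfer to the primary radical, or its dimerisation, may outrun addition to C-2, so that the redox-active ester is consumed without C–C bond formation; decarboxylation of the adduct may also stay incomplete. The fallback gives up the radical union and builds the pyrone ring around the chain by the classical condensation route. It sets out from 1 and 4 and comes back at 10. Acid 4 is esterified (MeOH, cat. H2SO4, reflux) to methyl 3-(4-hydroxy-3-methoxyphenyl)propanoate F1. Claisen condensation of the enolate of 1 with F1 (NaH, 5 equiv, THF, reflux, both phenols carried as phenoxides) should give 1-(2-hydroxy-4,5-dimethoxyphenyl)-5-(4-hydroxy-3-methoxyphenyl)pentane-1,3-dione F2. Acid cyclodehydration (HCl, MeOH, reflux) closes O1–C2 and should deliver 10 directly.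

Step 6. Palladium may aggregate before turnover, β-hydride elimination from the C-3 enolate may be slow, and the electron-rich arenes may undergo competing palladation. The fallback replaces catalytic dehydrogenation by halogenation–elimination. It sets out from 8 and comes back at 9. α-Bromination at C-3 (PhNMe3Br3, THF, rt) should give 4-[2-(3-bromo-6,7-dimethoxy-4-oxochroman-2-yl)ethyl]-2-methoxyphenyl acetate F3, and dehydrobromination (Et3N, EtOAc, reflux) should give 9.

Step 2. Hypochlorous acid may chlorinate the dimethoxy ring, and hydration at C-2 may open the pyrone during the oxidation. The fallback drops the C-3 carboxyl helper altogether. It sets out from 1 and comes back at 8. Condensation of 1 with DMF dimethyl acetal (toluene, 90 °C) should give (E)-3-(dimethylamino)-1-(2-hydroxy-4,5-dimethoxyphenyl)prop-2-en-1-one F4. Acid cyclisation (conc. HCl, CH2Cl2, rt) should give 6,7-dimethoxy-4H-chromen-4-one F5. A reductive photoredox Giese addition of the radical from 6 to C-2 of F5 (Ru(bpy)3(PF6)2, i-Pr2NEt, Hantzsch ester, CH2Cl2, blue LEDs) should then give 8.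

**Further compounds**
F1 | step 5 | methyl 3-(4-hydroxy-3-methoxyphenyl)propanoate | COC(=O)CCc1ccc(O)c(OC)c1
F2 | step 5 | 1-(2-hydroxy-4,5-dimethoxyphenyl)-5-(4-hydroxy-3-methoxyphenyl)pentane-1,3-dione | COc1cc(CCC(=O)CC(=O)c2cc(OC)c(OC)cc2O)ccc1O
F3 | step 6 | 4-[2-(3-bromo-6,7-dimethoxy-4-oxochroman-2-yl)ethyl]-2-methoxyphenyl acetate (racemic, trans expected) | COc1cc(CCC2Oc3cc(OC)c(OC)cc3C(=O)C2Br)ccc1OC(C)=O
F4 | step 2 | (E)-3-(dimethylamino)-1-(2-hydroxy-4,5-dimethoxyphenyl)prop-2-en-1-one | CN(C)/C=C/C(=O)c1cc(OC)c(OC)cc1O
F5 | step 2 | 6,7-dimethoxy-4H-chromen-4-one | COc1cc2occc(=O)c2cc1OC
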